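The earlier runs and the new flask were generated by integration for substances that don't exist, noise included.

Two constants carry this flask, and you can read both from the runs before reckoning anything.

| setting | cedar | birch | flask |
|---|---|---|---|
| L | 0.40 M | 0.40 M | 0.40 M |
| Q | 0.44 M | 0.29 M | 0.440 M |
| J | 0.020 M | 0.020 M | 0.0200 M |
| remark | the very flask that is asked about, followed so far | run made earlier |  |
| time |  |  | 1.0 h |
- cedar (time / min: G / %, L / %): 2.50: 0, 88; 6.00: 0, 72; 12.0: 8, 60; 30.0: 31, 27
- birch (time / min: G / %, L / %): 8.00: 5, 70; 20.0: 13, 42; 40.0: 29, 20; 60.0: 44, 8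

(each reading ± 1.5 percentage points)

- how much G the flask holds at 1.0 h, in percent of the L charged
- how much L the flask holds at 1.0 h, in percent of the L charged

In cedar L falls first-order with a half-life of 16.1 min. I take G's rate as k[Q] times the intermediate, counting as intermediate whatever is neither L nor G and spending one Q per G. Cedar from 12.0 min to 30.0 min gives k = 0.00159 M⁻¹ s⁻¹, and birch from 20.0 min to 60.0 min gives nearly the same, 0.00158 M⁻¹ s⁻¹. At the charged [Q] that makes 16.5 min, the capture half-life: the pseudo-first-order half-life of the intermediate against Q. It matches L's half-life, so the intermediate stays high, 42.0% at 30.0 min. Holding it there, my reckoning lets [Q] decay from 0.316 M and gives G 61.2% and L 7.44%. I expect less G than that, since L, which I take to feed the intermediate, falls on from 27% to that figure.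

The forecast stood higher on G, at 66% (57% to 73%), with L at 7.5% (5% to 10%), and held that G “then rises almost linearly”.

The flask gives G 54.9% and L 8.68%.

    L → Z (k = 6.60 × 10⁻⁴ s⁻¹)
    Q + Z → G (k = 0.00170 M⁻¹ s⁻¹)
    L + J → X (k = 0.00890 M⁻¹ s⁻¹)
    Z → E (k = 5.50 × 10⁻⁵ s⁻¹)

At 1.0 h the flask keeps 50% of its Q, so on my k, as read from the runs, the capture half-life at that [Q] comes to 33.0 min, twice its value at the charge, and G gained 25 percentage points over the last half of the time. On the same reading, the neighbour charged with 0.18 M of Q starts at a capture half-life of 40.4 min, 2.51 times the half-life I read for L in cedar. Its L still reaches 8.68%, but at 1.0 h it holds Z 49.5% and G 28.7%.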